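## Retrosynthetic overview
1. Vitedoin A comes from chemoselective reduction of the saturated C2-CHO of the 1-aryl-1,2-dihydronaphthalene-2,3-dicarbaldehyde **10**. The conjugated C3-CHO is left intact.
2. **10** is made in one pot by an amine-catalysed cascade. An o-formyl benzhydrol lactol ionises to a p-quinone methide, and the succinaldehyde enamine adds 1,6 to it (setting C1 and C2). An intramolecular aldol condensation then closes the only new ring (C3=C4).
3. The lactol comes from ArMgBr addition to a bromo-aldehyde, followed by Br/Li exchange and DMF formylation, then desilylation.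
4. Starting materials: 3-hydroxy-2-methoxybenzaldehyde, 4-bromo-2-methoxyphenol and succinaldehyde.

Assumptions: the target is the trans-(1S,2R) isomer as drawn. Succinaldehyde (**9**) is freshly prepared from commercial 2,5-dimethoxytetrahydrofuran by brief aqueous acid hydrolysis and used as a solution.

## Route

**Step 1**
Reactants: **1** 3-hydroxy-2-methoxybenzaldehyde
Product: **2** 6-bromo-3-hydroxy-2-methoxybenzaldehyde
Conditions: NBS, MeCN, 0 °C → rt
Reagents that add atoms: NBS, O=C1CCC(=O)N1Br
Why: Electrophilic aromatic bromination goes para to the strongly activating OH (C6), as in isovanillin bromination. This places Br where C4a of the target will be.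

**Step 2**
Reactants: **2**
Product: **3** 6-bromo-3-(tert-butyldimethylsilyloxy)-2-methoxybenzaldehyde
Conditions: TBSCl, imidazole, DMF, rt
Reagents that add atoms: TBSCl, C[Si](C)(C(C)(C)C)Cl
Why: Silyl protection of the phenol makes it compatible with the later Grignard and alkyllithium steps.

**Step 3**
Reactants: **4** 4-bromo-2-methoxyphenol
Product: **5** 4-bromo-1-(tert-butyldimethylsilyloxy)-2-methoxybenzene
Conditions: TBSCl, imidazole, DMF, rt
Reagents that add atoms: TBSCl, C[Si](C)(C(C)(C)C)Cl
Why: Silyl protection allows the guaiacyl Grignard to be formed.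

**Step 4**
Reactants: **5** (as its ArMgBr, from Mg, THF, reflux) and **3**
Product: **6** (±)-(6-bromo-3-TBSO-2-methoxyphenyl)(4-TBSO-3-methoxyphenyl)methanol
Conditions: (a) **5**, Mg, THF, reflux; (b) add **3**, THF, −78 °C → rt; NH4Cl work-up
Reagents that add atoms: none
Why: Grignard 1,2-addition to the aldehyde gives the diarylcarbinol. Its carbinol stereocentre is racemic but is destroyed by ionisation in Step 7.

**Step 5**
Reactants: **6**
Product: **7** 3-(4-TBSO-3-methoxyphenyl)-4-methoxy-5-TBSO-1,3-dihydroisobenzofuran-1-ol (lactol, diastereomer mixture)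
Conditions: n-BuLi (2.2 equiv), THF, −78 °C; then DMF, −78 °C → 0 °C; aq. NH4Cl
Reagents that add atoms: DMF, CN(C)C=O (supplies the CHO carbon, later C4)
Why: The first equivalent of n-BuLi deprotonates the carbinol and the second does Br/Li exchange. DMF formylation gives the o-formyl benzhydrol, which closes spontaneously to the lactol.

**Step 6**
Reactants: **7**
Product: **8** 3-(4-hydroxy-3-methoxyphenyl)-4-methoxy-1,3-dihydroisobenzofuran-1,5-diol (lactol, in equilibrium with the open o-formyl benzhydrol)
Conditions: TBAF, AcOH (buffer), THF, 0 °C
Reagents that add atoms: none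
Why: Fluoride removes both aryl silyl ethers. Buffering with AcOH avoids base-induced aldehyde side reactions. This frees the 4'-OH needed for p-QM formation.

**Step 7 (key step)**
Reactants: **8** and **9** succinaldehyde (3 equiv)
Product: **10** (1S,2R)-7-hydroxy-1-(4-hydroxy-3-methoxyphenyl)-8-methoxy-1,2-dihydronaphthalene-2,3-dicarbaldehyde
Conditions: (R)-α,α-diphenylprolinol TMS ether·TFA (20 mol%), TFA (10 mol%), toluene/HFIP 9:1, 4 Å MS, 0 °C → rt, 48 h
Reagents that add atoms: none
Why: Proposed new method: acid opens lactol **8** at its doubly benzylic C–O bond, pushed by the para-OH, to give an o-formylaryl p-quinone methide. The (R)-diarylprolinol silyl ether forms the E-s-trans enamine of succinaldehyde, which adds 1,6 to the QM anti to the bulky silyloxy-diarylmethyl group, through a synclinal Seebach-type TS as in its nitroalkene Michael additions. This sets C1 (S) and C2 (R in the final product, trans). The remote CH2CHO then forms a second enamine, which undergoes intramolecular aldol onto the ortho ArCHO (6-enolexo) and E1cB dehydration to the conjugated enal. The closest known reactions are amine-catalysed 1,6-additions of aldehydes to p-QMs and amine-catalysed Michael/aldol-condensation annulations to chromenes and dihydroquinolines.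

**Step 8**
Reactants: **10**
Product: **11** Vitedoin A, (1S,2R)-7-hydroxy-1-(4-hydroxy-3-methoxyphenyl)-2-(hydroxymethyl)-8-methoxy-1,2-dihydronaphthalene-3-carbaldehyde
Conditions: NaBH(OAc)3 (1.1 equiv), CH2Cl2/THF, −10 °C, 1 h
Reagents that add atoms: none (hydride only)
Why: The hindered but unconjugated aliphatic aldehyde is reduced much faster than the push–pull enal, which is deactivated by the para-hydroxyl. No stereocentre is touched.

## Compound list
1 | 3-hydroxy-2-methoxybenzaldehyde | COc1c(O)cccc1C=O | starting material
2 | 6-bromo-3-hydroxy-2-methoxybenzaldehyde | COc1c(O)ccc(Br)c1C=O | intermediate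
3 | 6-bromo-3-(TBSO)-2-methoxybenzaldehyde | COc1c(O[Si](C)(C)C(C)(C)C)ccc(Br)c1C=O | intermediate
4 | 4-bromo-2-methoxyphenol | COc1cc(Br)ccc1O | starting material
5 | 4-bromo-1-(TBSO)-2-methoxybenzene | COc1cc(Br)ccc1O[Si](C)(C)C(C)(C)C | intermediate
6 | (±)-(6-bromo-3-TBSO-2-methoxyphenyl)(4-TBSO-3-methoxyphenyl)methanol | COc1cc(C(O)c2c(Br)ccc(O[Si](C)(C)C(C)(C)C)c2OC)ccc1O[Si](C)(C)C(C)(C)C | intermediate
7 | bis-TBS 3-aryl-1-hydroxyphthalan (lactol) | OC1OC(c2ccc(O[Si](C)(C)C(C)(C)C)c(OC)c2)c2c1ccc(O[Si](C)(C)C(C)(C)C)c2OC | intermediate
8 | 3-(4-hydroxy-3-methoxyphenyl)-4-methoxy-1,3-dihydroisobenzofuran-1,5-diol | OC1OC(c2ccc(O)c(OC)c2)c2c1ccc(O)c2OC | intermediate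
9 | succinaldehyde | O=CCCC=O | starting material
10 | (1S,2R)-dialdehyde | COc1cc([C@H]2c3c(ccc(O)c3OC)C=C(C=O)[C@@H]2C=O)ccc1O | intermediate
11 | Vitedoin A | COc1cc([C@H]2c3c(ccc(O)c3OC)C=C(C=O)[C@@H]2CO)ccc1O | target

## Totals
Total steps: 8.
Longest linear sequence: 7 (1 → 2 → 3 → 6 → 7 → 8 → 10 → 11, i.e. Steps 1, 2, 4, 5, 6, 7, 8).

## Three steps most likely to fail
1. **Step 7 (proposed new cascade).** Risks are a diaryl p-QM that is too hindered or too short-lived, competing indane formation through the C2 enamine, succinaldehyde oligomerisation, and the wrong C1/C2 relative configuration.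
   Fallback: abandon the cascade and use an Evans auxiliary route.
   - Cu-catalysed diastereoselective 1,4-addition of Ar'MgBr to the (E)-ArA-cinnamoyl oxazolidinone sets C1.
   - Titanium-enolate allylation sets C2.
   - LiBH4 removes the auxiliary to give the C2–CH2OH, which is silylated.
   - Ozonolysis gives the 4-arylbutanal.
   - Acid Friedel–Crafts cyclodehydration at C4a (para to the O-substituent) gives the dihydronaphthalene.
   - Vilsmeier formylation at C3 and desilylation complete the synthesis.
2. **Step 8 (chemoselective aldehyde reduction).** The enal could be over-reduced, or C2 could epimerise.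
   Fallback: reduce both aldehydes (Luche, NaBH4/CeCl3) to the diol, re-protect the phenols as TBS ethers, oxidise only the allylic alcohol with MnO2, then remove the silyl groups with TBAF.
3. **Step 5 (Br/Li exchange and formylation on the lithium alkoxide).** The hindered, electron-rich aryl bromide may exchange poorly or give protonation or butyl addition.
   Fallback: replace the organolithium with Pd-catalysed reductive carbonylation of the aryl bromide (Pd(OAc)2/cataCXium A, CO/H2) on the free benzhydrol, which closes to the same lactol.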